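**Assumption:** spongian (labdane) atom numbers are used throughout; commercial (−)-sclareol is (5S,8R,9R,10S,13R), which is the absolute series the target SMILES requires (C8, C13 and C14 map directly; C5 and C9 follow from the stereospecific 1,2-shift).

## Retrosynthetic overview

1. 14 ⇐ 13 (Mitsunobu acetylation inverts C12) ⇐ 12 (C12 hydroxylation of the δ-lactone).
2. 12 ⇐ 9 in one flask: the ring C ε-lactone ionizes at C9–O, C5 shifts from C10 to C9 (ring B 6→5, ring A 6→7, Δ10(20) by loss of H-20), and the freed C11 acid closes onto C15–OH.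
3. 9 ⇐ 8: Baeyer–Villiger scission of C9–C11 in a spongian-type 11-ketone.
4. 8 ⇐ 4: allylic oxidations at C16 and C11, then α-face hydrogenation of isocopal-12-ene.
5. 4 ⇐ 1: ring C by cation–olefin cyclization of a sclareol-derived labdane (rings A and B from the chiral pool). Ring order: ring C, ε-lactone, cyclopentane and cycloheptane together, δ-lactone.

## Route

Step 1
Reactants: 1 (−)-sclareol
Product: 2 (13R)-labd-14-ene-8α,13-diyl bis(methoxyacetate)
Conditions: MeOCH2COCl, PhNMe2, CH2Cl2, 0 → 40 °C
Reagents that add atoms: methoxyacetyl chloride, COCC(Cl)=O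
Why: Esterification of both tertiary hydroxyls with an acyl chloride and a weak amine base, as for sclareol diacetate; no stereocentre is touched, and the methoxyacetate at C15 can later be removed in the presence of acetates.

Step 2
Reactants: 2 (13R)-labd-14-ene-8α,13-diyl bis(methoxyacetate)
Product: 3 (13E)-labd-13-ene-8α,15-diyl bis(methoxyacetate)
Conditions: PdCl2(MeCN)2 (5 mol %), THF, 25 °C
Reagents that add atoms: none
Why: Palladium-catalysed [3,3]-sigmatropic allylic ester transposition moves the tertiary allylic ester to the primary position and gives the more stable trisubstituted (E)-alkene; the C13 stereocentre is erased.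

Step 3
Reactants: 3 (13E)-labd-13-ene-8α,15-diyl bis(methoxyacetate)
Product: 4 isocopal-12-en-15-yl methoxyacetate
Conditions: FSO3H (5 equiv), 2-nitropropane, −78 °C; Et3N quench
Reagents that add atoms: none
Why: Cation–olefin cyclization (Stork–Eschenmoser type, as in spongian biosynthesis): the superacid ionizes the C8 ester, C14 of the (E)-alkene captures the cation through a chair so the new C8–C14 bond is equatorial (8β-CH3 axial, 14α-H, C15 β), and the C13 cation loses H-12 to give the Δ12 alkene.

Step 4
Reactants: 4 isocopal-12-en-15-yl methoxyacetate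
Product: 6 16-acetoxyisocopal-12-en-15-yl methoxyacetate, via allylic alcohol 5 (not isolated)
Conditions: SeO2 (30 mol %), t-BuOOH, CH2Cl2, 25 °C; then Ac2O, pyridine, DMAP (cat.), 0 °C
Reagents that add atoms: tert-butyl hydroperoxide, CC(C)(C)OO; acetic anhydride, CC(=O)OC(C)=O
Why: SeO2 allylic oxidation (ene reaction then [2,3]-shift) attacks the methyl group on the more substituted alkene carbon in preference to the C14 methine; the primary allylic alcohol is acetylated in the same flask.

Step 5
Reactants: 6 16-acetoxyisocopal-12-en-15-yl methoxyacetate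
Product: 7 16-acetoxy-11-oxoisocopal-12-en-15-yl methoxyacetate
Conditions: CrO3, 3,5-dimethylpyrazole, CH2Cl2, −20 °C
Reagents that add atoms: chromium trioxide, O=[Cr](=O)=O
Why: Chromium-mediated allylic oxidation of the ring CH2 next to the CH= terminus (C11), the standard way from Δ12 terpenoids to 11-oxo-12-enes.

Step 6
Reactants: 7 16-acetoxy-11-oxoisocopal-12-en-15-yl methoxyacetate
Product: 8 16-acetoxy-11-oxo-13αH-isocopalan-15-yl methoxyacetate
Conditions: H2 (1 atm), PtO2 (5 mol %), EtOAc, 25 °C
Reagents that add atoms: none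
Why: Catalytic hydrogenation of the enone C=C; syn delivery from the α-face (the β-face carries the axial 8β and 10β methyls) sets 13α-H and leaves CH2OAc β (axial); C13 is β to the ketone and cannot epimerize, and platinum limits allylic C–O hydrogenolysis.

Step 7
Reactants: 8 16-acetoxy-11-oxo-13αH-isocopalan-15-yl methoxyacetate
Product: 9 16-acetoxy-15-(methoxyacetoxy)-9,11-seco-13αH-isocopalan-11,9β-olide (ring C ε-lactone)
Conditions: (CF3CO)2O, H2O2·urea, Na2HPO4, CH2Cl2, 0 → 25 °C
Reagents that add atoms: hydrogen peroxide–urea (source of the inserted oxygen via CF3CO3H), NC(N)=O.OO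
Why: Baeyer–Villiger oxidation with the most reactive common peracid; the peracid adds from the open α-face, the secondary C9 migrates in preference to the primary C12 with retention to give the C9β–O bond, and loss of three syn-axial contacts at C11 drives the Criegee step.

Step 8
Reactants: 9 ring C ε-lactone
Product: 12 12-deacetoxy target δ-lactone, via seco acid 10 (not isolated), via hydroxy acid 11 (not isolated)
Conditions: Yb(OTf)3 (20 mol %), (CF3)2CHOH, 40 °C; then MeOH, 25 °C
Reagents that add atoms: none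
Why: Proposed new method: the Lewis acid in the ionizing solvent activates the lactone carbonyl; the C9–O bond (β-equatorial, antiperiplanar to C5–C10) heterolyses with concerted 1,2-shift of C5 from C10 to C9 (Wagner–Meerwein; inversion at C9, retention at C5, hence 5α-H and 9α-H cis and both trans to 8β-CH3); the tertiary C10 cation loses H-20 to the carboxylate held on the same face, giving the exocyclic alkene and the C11 acid; after MeOH is added the same catalyst cleaves the methoxyacetate but not the acetate, and the C15 alcohol lactonizes onto C11; the closest known reaction types are solvolytic ring contraction/expansion of neopentyl-type esters and sulfonates, acid-induced alkyl–oxygen cleavage of esters of tertiary-like carbons, and Yb(OTf)3-catalysed methanolysis of methoxyacetates beside acetates.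

Step 9
Reactants: 12 12-deacetoxy target δ-lactone
Product: 13 (12R)-12-hydroxy δ-lactone (OH trans to CH2OAc)
Conditions: NaN(SiMe3)2 (1.1 equiv), THF, −78 °C; 2-(phenylsulfonyl)-3-phenyloxaziridine, −78 °C; aq. NH4Cl
Reagents that add atoms: 2-(phenylsulfonyl)-3-phenyloxaziridine, O=S(=O)(N1OC1c1ccccc1)c1ccccc1
Why: Enolate hydroxylation with an N-sulfonyloxaziridine (Davis oxidation); the lactone CH2 is clearly more acidic than the acetate CH3, so one equivalent of base at −78 °C deprotonates C12, and the oxidant adds anti to the neighbouring C13 substituent to give the alcohol trans to CH2OAc.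

Step 10
Reactants: 13 (12R)-12-hydroxy δ-lactone
Product: 14 target CNP0333014.1
Conditions: AcOH, PPh3, DIAD, THF, 0 → 25 °C
Reagents that add atoms: acetic acid, CC(O)=O
Why: Mitsunobu esterification; SN2 displacement of the activated α-hydroxy lactone by acetate inverts C12 and places OAc cis to the C13 CH2OAc, as in the target (12S).

## Compound list

1 | (−)-sclareol, (13R)-labd-14-ene-8α,13-diol | C=C[C@](C)(O)CC[C@@H]1[C@@]2(C)CCCC(C)(C)[C@@H]2CC[C@@]1(C)O | starting material
2 | (13R)-labd-14-ene-8α,13-diyl bis(methoxyacetate) | C=C[C@](C)(OC(=O)COC)CC[C@@H]1[C@@]2(C)CCCC(C)(C)[C@@H]2CC[C@@]1(C)OC(=O)COC | intermediate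
3 | (13E)-labd-13-ene-8α,15-diyl bis(methoxyacetate) | COCC(=O)OC/C=C(\C)CC[C@@H]1[C@@]2(C)CCCC(C)(C)[C@@H]2CC[C@@]1(C)OC(=O)COC | intermediate
4 | isocopal-12-en-15-yl methoxyacetate (5α-H, 9α-H, 14α-H, 8β-CH3, 10β-CH3) | COCC(=O)OC[C@@H]1C(C)=CC[C@@H]2[C@@]3(C)CCCC(C)(C)[C@@H]3CC[C@@]12C | intermediate
5 | 16-hydroxyisocopal-12-en-15-yl methoxyacetate | COCC(=O)OC[C@@H]1C(CO)=CC[C@@H]2[C@@]3(C)CCCC(C)(C)[C@@H]3CC[C@@]12C | intermediate (not isolated)
6 | 16-acetoxyisocopal-12-en-15-yl methoxyacetate | COCC(=O)OC[C@@H]1C(COC(C)=O)=CC[C@@H]2[C@@]3(C)CCCC(C)(C)[C@@H]3CC[C@@]12C | intermediate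
7 | 16-acetoxy-11-oxoisocopal-12-en-15-yl methoxyacetate | COCC(=O)OC[C@@H]1C(COC(C)=O)=CC(=O)[C@@H]2[C@@]3(C)CCCC(C)(C)[C@@H]3CC[C@@]12C | intermediate
8 | 16-acetoxy-11-oxo-13αH-isocopalan-15-yl methoxyacetate (13β-CH2OAc axial) | COCC(=O)OC[C@@H]1[C@H](COC(C)=O)CC(=O)[C@@H]2[C@@]3(C)CCCC(C)(C)[C@@H]3CC[C@@]12C | intermediate
9 | ring C ε-lactone, 16-acetoxy-15-(methoxyacetoxy)-9,11-seco-13αH-isocopalan-11,9β-olide | COCC(=O)OC[C@@H]1[C@H](COC(C)=O)CC(=O)O[C@@H]2[C@@]3(C)CCCC(C)(C)[C@@H]3CC[C@@]12C | intermediate
10 | seco acid, cis-hydroazulene (5α-H, 9α-H, 8β-CH3, Δ10(20)) with C8 side chain CH(CH2OCOCH2OMe)–CH(CH2OAc)–CH2–CO2H | C=C1CCCC(C)(C)[C@@H]2CC[C@@](C)([C@H](COC(=O)COC)[C@H](COC(C)=O)CC(O)=O)[C@H]12 | intermediate (not isolated)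
11 | hydroxy acid, 15-hydroxy analogue of 10 | C=C1CCCC(C)(C)[C@@H]2CC[C@@](C)([C@H](CO)[C@H](COC(C)=O)CC(O)=O)[C@H]12 | intermediate (not isolated)
12 | 12-deacetoxy target, δ-lactone (11,15-olide) with 13-CH2OAc trans to the hydroazulenyl group | C=C1CCCC(C)(C)[C@@H]2CC[C@@](C)([C@@H]3COC(=O)C[C@H]3COC(C)=O)[C@H]12 | intermediate
13 | (12R)-12-hydroxy δ-lactone, OH trans to CH2OAc | C=C1CCCC(C)(C)[C@@H]2CC[C@@](C)([C@@H]3COC(=O)[C@H](O)[C@H]3COC(C)=O)[C@H]12 | intermediate
14 | target CNP0333014.1, (12S)-acetate | C=C1CCCC(C)(C)[C@@H]2CC[C@@](C)([C@@H]3COC(=O)[C@@H](OC(C)=O)[C@H]3COC(C)=O)[C@H]12 | target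

## Step count and risks

Total steps: 10. Longest linear sequence: 10 (1 → 14; fully linear).

**Step 7 (Baeyer–Villiger).** The C11 carbonyl is flanked on its β-face by three syn-axial groups (8β-CH3, 10β-CH3, 13β-CH2OAc), and 11-oxo terpenoids of this type are known to resist peracids, so this is the step most likely to be too slow. The fallback sets out from 8 and returns at 9, replacing oxygen insertion by alkene cleavage. Ketone 8 is reduced from the α-face with NaBH4 (EtOH/THF) to the 11β-alcohol F1. Trans-diaxial dehydration (POCl3, pyridine) gives the Δ9(11)-alkene F2. Ozonolysis with H2O2/HCO2H work-up gives the 9-oxo-9,11-seco-11-oic acid F3. NaBH4 reduction of the C9 ketone from the α-face gives the 9β-hydroxy acid F4, which is closed with 2,4,6-trichlorobenzoyl chloride, Et3N and DMAP to ε-lactone 9.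

**Step 8 (ionization, 1,2-shift and lactonization).** The carboxylate may be too poor a leaving group under these conditions. Other hazards are a competing shift of C7 (from C8 to C9) to a hydrindane, and proton loss to endocyclic alkenes. The fallback sets out from 9 and returns at 12. Yb(OTf)3 in MeOH is used first: the methoxyacetate is cleaved and the freed C15 alcohol opens the strained ε-lactone to the δ-lactone 9β-alcohol F5. Tf2O with 2,6-di-tert-butyl-4-methylpyridine (CH2Cl2, −78 → 0 °C) then makes the C9 triflate, which ionizes with the same C5 shift and proton loss under buffered, non-acidic conditions to give 12.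

**Step 9 (C12 hydroxylation).** The free enolate may deprotonate or attack the C16 acetate, and the facial selectivity is only predicted. The fallback sets out from 12 and returns at 13. NaN(SiMe3)2 is added to 12 premixed with Me3SiCl at −78 °C, so the enolate is trapped as it forms to give the silyl ketene acetal F6. This electron-rich alkene is oxidized with dimethyldioxirane (acetone, −78 °C; Rubottom-type) in preference to the exocyclic alkene, and aqueous citric acid then gives 13.

Further compounds
F1 | step 7 | 16-acetoxy-11β-hydroxy-13αH-isocopalan-15-yl methoxyacetate | COCC(=O)OC[C@@H]1[C@H](COC(C)=O)C[C@H](O)[C@@H]2[C@@]3(C)CCCC(C)(C)[C@@H]3CC[C@@]12C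
F2 | step 7 | 16-acetoxy-13αH-isocopal-9(11)-en-15-yl methoxyacetate | COCC(=O)OC[C@@H]1[C@H](COC(C)=O)CC=C2[C@@]3(C)CCCC(C)(C)[C@@H]3CC[C@@]12C
F3 | step 7 | 16-acetoxy-15-(methoxyacetoxy)-9-oxo-9,11-seco-13αH-isocopalan-11-oic acid | O=C1[C@@]2(C)CCCC(C)(C)[C@@H]2CC[C@@]1(C)[C@H](COC(=O)COC)[C@H](COC(C)=O)CC(O)=O
F4 | step 7 | 16-acetoxy-9β-hydroxy-15-(methoxyacetoxy)-9,11-seco-13αH-isocopalan-11-oic acid | O[C@@H]1[C@@]2(C)CCCC(C)(C)[C@@H]2CC[C@@]1(C)[C@H](COC(=O)COC)[C@H](COC(C)=O)CC(O)=O
F5 | step 8 | 16-acetoxy-9β-hydroxy-9,11-seco-13αH-isocopalan-11,15-olide (δ-lactone 9β-alcohol) | O[C@@H]1[C@@]2(C)CCCC(C)(C)[C@@H]2CC[C@@]1(C)[C@@H]3COC(=O)C[C@H]3COC(C)=O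
F6 | step 9 | trimethylsilyl ketene acetal of 12 | C=C1CCCC(C)(C)[C@@H]2CC[C@@](C)([C@@H]3COC(O[Si](C)(C)C)=C[C@H]3COC(C)=O)[C@H]12
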